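You charge 10 mM of J, and each X takes 3 Z, so this flask must draw 30.0 mM of Z into a solution that saturates at 1.4 mM and starts with none dissolved.

| setting | teal | ochre | flask |
|---|---|---|---|
| J | 5 mM | 7.5 mM | 10 mM |
| Z | 1.4 mM (held) | 1.4 mM (held) | 1.4 mM (held) |
| remark | run made earlier | run made earlier |  |
| time |  |  | 25 h |

- teal (time / h: X / %, J / %): 0.500: 20.5, 11.1; 0.833: 63.3, 0; 1.50: 94.6, 0; 3.00: 82.4, 0; 5.00: 73.6, 0; 8.00: 56.4, 0; 15.0: 34.3, 0
- ochre (time / h: X / %, J / %): 0.500: 8.6, 21.7; 0.833: 30.0, 6.3; 1.50: 92.3, 0.3; 3.00: 85.1, 0; 5.00: 73.8, 0.2; 8.00: 58.4, 0.5; 15.0: 31.9, 0.6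

(each reading ± 1 percentage point)

- at the start none of Z is in solution

1. the moment within 25 h at which there is most X
2. the amount of X, in percent of the J charged, at that time

Take ochre in slow motion, its charge being nearest. At the first reading J is going ahead of X: at 0.500 h J reads 21.7 % and X 8.6 %. In the middle, at 0.833 h, J reads 6.3 % and X 30.0 %, so 63.7 % of the charge is read as neither. X then climbs at 0.934 /h, as a share of the charge, to 92.3 % at 1.50 h.

What matters next is the decline. From 3.00 h to 15.0 h the two runs give a mean first-order rate constant, which I call the leak, 0.0774 /h, the share of X lost each hour. At the top of ochre's climb the leak takes 0.0714 /h, far less than the mean gain, so the peak comes when the gain has sunk to that size.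

Now run the leak backwards. Ochre's 85.1 % at 3.00 h is what a whole charge of X born at one instant, 0.916 h, would have left. If the Z feed stays as in ochre, times scale with the charge: this flask's X is born around 1.22 h and its climb ends near 2.17 h. My reckoning is therefore 92.9 % at that time.

The forecast says 90.5 % (86 % to 94 %) at 2 h (1.7 h to 2.5 h), lower than my reckoning and earlier: “Formation looks limited by gas supply, not kinetics”.

The flask peaks at 2.02 h with 93.5 % of X, while the other product D stands at 5.89 %.

    J + Q → E (k = 330 /M/min)
    Q + E → G (k = 230 /M/min)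
    Q + G → X (k = 150 /M/min)
    X → D (k = 0.00130 /min)
    Z ⇌ Q, rate k5*(csat - [Q]) (kL = 0.250 /min)

From that peak the leak gives 15.8 % at 25 h, and this flask holds 15.7 % of X then. For the same flask read at 6.0 h it gives 68.7 %, and that flask holds 69.0 %.

The data come from a simulation on assumed constants.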